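**Strategy.** The eight-membered carbocycle is not closed directly but grown from a six-membered ring. Its C5 carbinol and C8–C9 cyclopropane (cycloocta[c]furan numbering) are read as a masked cyclooct-4-enone, the retron of a Claisen rearrangement. A trans-lactone-fused 2-methylidene-6-[(E)-propenyl]tetrahydropyran, locked with the propenyl group axial, rearranges on heating: C6–C7 forms, the ring C–O bond breaks and the pyran expands by two atoms to the cyclooctenone, while its carbinol configuration is relayed to the C7 methyl centre. One copper-catalysed conjugate addition sets the first stereocentre; Michael, aldol, Claisen, hydride and hydroxyl-directed cyclopropanation steps relay it to all the others.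

Key step: step 10

Remark: carbocycle atoms are numbered as in cycloocta[c]furan (C1 lactone carbonyl, O2, C3, C3a, C4 to C9, C9a). TBS = tert-butyldimethylsilyl, TBDPS = tert-butyl(diphenyl)silyl. The lithium amide, the aluminium and boron hydrides and diethylzinc are taken as purchased solutions. Of the two enantiomers of the phosphoramidite ligand in step 2, the one that gives the 4S lactone is used.

Step 1
Reactants: 1 (tert-butyldimethylsilyloxy)acetaldehyde; 2 tert-butyl (triphenylphosphoranylidene)acetate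
Product: 3 tert-butyl (2E)-4-[(tert-butyldimethylsilyl)oxy]but-2-enoate
Conditions: CH2Cl2, rt
Reagents that add atoms: none
Why: Wittig olefination with the ester-stabilised ylide should give the (E)-enoate selectively.

Step 2
Reactants: 4 5-bromo-2-methylpent-2-ene; 5 furan-2(5H)-one
Product: 8 (4S)-4-(4-methylpent-3-en-1-yl)dihydrofuran-2(3H)-one, via homoprenylmagnesium bromide 6 (not isolated), via bis(homoprenyl)zinc 7 (not isolated)
Conditions: 4, Mg, THF; ZnCl2 (0.5 equiv), then 1,4-dioxane, filter; Cu(OTf)2 (2 mol %), O,O'-(1,1'-binaphthyl-2,2'-diyl) N,N-bis(1-phenylethyl)phosphoramidite (4 mol %), PhMe, −30 °C, slow addition of 5; 1 M HCl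
Reagents that add atoms: none
Why: Copper-catalysed asymmetric conjugate addition of the dialkylzinc (made by Grignard formation and transmetalation) to the unsaturated lactone, in which the chiral copper–phosphoramidite complex selects the enoate face and sets C4 as S, the only stereocentre of the route set by a catalyst.

Step 3
Reactants: 8 (4S)-4-(4-methylpent-3-en-1-yl)dihydrofuran-2(3H)-one; 3 tert-butyl (2E)-4-[(tert-butyldimethylsilyl)oxy]but-2-enoate
Product: 9 tert-butyl (3S)-4-[(tert-butyldimethylsilyl)oxy]-3-[(3R,4S)-4-(4-methylpent-3-en-1-yl)-2-oxotetrahydrofuran-3-yl]butanoate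
Conditions: LiN(i-Pr)2 (1.05 equiv), THF, −78 °C; then 3, −78 °C; AcOH
Reagents that add atoms: none
Why: Michael addition of the lithium lactone enolate to the (E)-enoate: attack anti to the C4 substituent gives the 3,4-trans lactone, and the chelated eight-membered transition state of an enolate whose α-substituent is trans to O–Li should give the syn relation between ring C4 and the new CH(CH2OTBS) centre (3S).

Step 4
Reactants: 9 tert-butyl (3S)-4-[(tert-butyldimethylsilyl)oxy]-3-[(3R,4S)-4-(4-methylpent-3-en-1-yl)-2-oxotetrahydrofuran-3-yl]butanoate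
Product: 10 tert-butyl (3S)-4-[(tert-butyldimethylsilyl)oxy]-3-[(3R,4S)-2-hydroxy-4-(4-methylpent-3-en-1-yl)tetrahydrofuran-3-yl]butanoate (lactol, anomeric mixture)
Conditions: i-Bu2AlH (1.1 equiv), CH2Cl2, −78 °C; aq. KNaC4H4O6
Reagents that add atoms: none
Why: Partial reduction of the γ-lactone to the lactol by i-Bu2AlH, which should leave the tert-butyl ester untouched at −78 °C; only the inconsequential anomeric centre is formed.

Step 5
Reactants: 10 tert-butyl (3S)-4-[(tert-butyldimethylsilyl)oxy]-3-[(3R,4S)-2-hydroxy-4-(4-methylpent-3-en-1-yl)tetrahydrofuran-3-yl]butanoate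
Product: 11 tert-butyl (3S,4R,5S)-3-{[(tert-butyldimethylsilyl)oxy]methyl}-4-ethynyl-5-(hydroxymethyl)-9-methyldec-8-enoate
Conditions: dimethyl (1-diazo-2-oxopropyl)phosphonate, K2CO3, MeOH, 0 °C to rt
Reagents that add atoms: dimethyl (1-diazo-2-oxopropyl)phosphonate, COP(=O)(OC)C(=[N+]=[N-])C(C)=O
Why: Ohira–Bestmann (Seyferth–Gilbert) homologation of the hydroxy aldehyde in equilibrium with the lactol adds the terminal alkyne carbon and frees the primary alcohol, the α-branched centre being retained under the mild carbonate conditions.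

Step 6
Reactants: 11 tert-butyl (3S,4R,5S)-3-{[(tert-butyldimethylsilyl)oxy]methyl}-4-ethynyl-5-(hydroxymethyl)-9-methyldec-8-enoate
Product: 12 tert-butyl (3S,4R,5S)-3-{[(tert-butyldimethylsilyl)oxy]methyl}-5-({[tert-butyl(diphenyl)silyl]oxy}methyl)-4-ethynyl-9-methyldec-8-enoate
Conditions: t-BuPh2SiCl, imidazole, DMF, rt
Reagents that add atoms: tert-butyl(chloro)diphenylsilane, CC(C)(C)[Si](Cl)(c1ccccc1)c1ccccc1
Why: Standard silylation of the only free (primary) hydroxyl as the acid-stable TBDPS ether.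

Step 7
Reactants: 12 tert-butyl (3S,4R,5S)-3-{[(tert-butyldimethylsilyl)oxy]methyl}-5-({[tert-butyl(diphenyl)silyl]oxy}methyl)-4-ethynyl-9-methyldec-8-enoate
Product: 14 (4S)-4-[(3S,4S)-4-({[tert-butyl(diphenyl)silyl]oxy}methyl)-8-methylnon-7-en-1-yn-3-yl]dihydrofuran-2(3H)-one, via hydroxy ester 13 (not isolated)
Conditions: TsOH·H2O (0.1 equiv), MeOH, 0 °C; then PhMe, 60 °C
Reagents that add atoms: none
Why: Acid-catalysed methanolysis removes the primary TBS ether in the presence of TBDPS, and the γ-hydroxy tert-butyl ester then closes to the γ-lactone (acid-catalysed transesterification, 5-exo-trig) with loss of tert-butanol.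

Step 8
Reactants: 14 (4S)-4-[(3S,4S)-4-({[tert-butyl(diphenyl)silyl]oxy}methyl)-8-methylnon-7-en-1-yn-3-yl]dihydrofuran-2(3H)-one; 15 (2E)-but-2-enal
Product: 16 (3S,4R)-4-[(3R,4S)-4-({[tert-butyl(diphenyl)silyl]oxy}methyl)-8-methylnon-7-en-1-yn-3-yl]-3-[(1S,2E)-1-hydroxybut-2-en-1-yl]dihydrofuran-2(3H)-one
Conditions: LiN(i-Pr)2 (2.2 equiv), THF, −78 °C; 15 (1.0 equiv), −78 °C, 5 min; AcOH
Reagents that add atoms: none
Why: 1,2-Aldol addition of the lithium lactone enolate (the second equivalent of base holds the alkyne as the far less reactive acetylide): attack anti to the C4 branch gives the 3,4-trans lactone, and the Zimmerman–Traxler chair of the enolate with its α-carbon trans to O–Li should give the anti (1S) carbinol.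

Step 9
Reactants: 16 (3S,4R)-4-[(3R,4S)-4-({[tert-butyl(diphenyl)silyl]oxy}methyl)-8-methylnon-7-en-1-yn-3-yl]-3-[(1S,2E)-1-hydroxybut-2-en-1-yl]dihydrofuran-2(3H)-one
Product: 17 (3aS,4S,7R,7aR)-7-[(2S)-1-{[tert-butyl(diphenyl)silyl]oxy}-6-methylhept-5-en-2-yl]-6-methylidene-4-[(1E)-prop-1-en-1-yl]hexahydro-1H-furo[3,4-c]pyran-3-one
Conditions: AuCl (5 mol %), K2CO3 (10 mol %), MeCN, rt; filtration through basic Al2O3
Reagents that add atoms: none
Why: Gold-catalysed 6-exo-dig hydroalkoxylation (cycloisomerisation) of the hex-5-yn-1-ol unit closes the tetrahydropyran as the exocyclic enol ether without touching a stereocentre, the carbonate buffer keeping the double bond exocyclic.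

Step 10
Reactants: 17 (3aS,4S,7R,7aR)-7-[(2S)-1-{[tert-butyl(diphenyl)silyl]oxy}-6-methylhept-5-en-2-yl]-6-methylidene-4-[(1E)-prop-1-en-1-yl]hexahydro-1H-furo[3,4-c]pyran-3-one
Product: 18 (3aR,4R,7S,8Z,9aR)-4-[(2S)-1-{[tert-butyl(diphenyl)silyl]oxy}-6-methylhept-5-en-2-yl]-7-methyl-3a,4,6,7-tetrahydrocycloocta[c]furan-1,5(3H,9aH)-dione
Conditions: PhMe (0.01 M), base-washed sealed tube, 180 °C
Reagents that add atoms: none
Why: On heating, the allyl vinyl ether embedded in 17 (CH2=C6–O5–C4–CH=CH–CH3, furo-pyran numbering) undergoes a concerted, suprafacial [3,3]-sigmatropic (Claisen) shift in which the methylidene carbon bonds to the propenyl terminus while the ring O5–C4 bond breaks, so that the six-membered pyran is enlarged by two atoms to the cyclooct-4-enone and the ring oxygen becomes the C5 ketone of 18. The closest known reaction type is the thermal Claisen ring expansion of 2-methylidene-6-vinyltetrahydropyrans to cyclooct-4-enones. The eight-membered ring is closed not end to end but by this pericyclic C6–C7 bond formation through a chair-like, bicyclo[3.3.1]-type transition state in which the pyran carbons bridge the two termini, which also forces the new C8=C9 double bond to be Z. The only new stereocentre, C7, is set by chirality transfer from the pyran carbinol carbon (4S in 17): the new bond forms on the face of the (E)-propenyl group from which the oxygen departs, which should give 7S. The step needs the propenyl group axial and syn to the enol ether π face, and the trans fusion of the lactone secures this by locking the chair with the propenyl group axial and the C7 side chain of 17 equatorial. Acid-induced migration of the exocyclic double bond into the ring is the competing path and is suppressed by base-washed glassware.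

Step 11
Reactants: 18 (3aR,4R,7S,8Z,9aR)-4-[(2S)-1-{[tert-butyl(diphenyl)silyl]oxy}-6-methylhept-5-en-2-yl]-7-methyl-3a,4,6,7-tetrahydrocycloocta[c]furan-1,5(3H,9aH)-dione
Product: 19 (3aR,4R,5S,7S,8Z,9aR)-4-[(2S)-1-{[tert-butyl(diphenyl)silyl]oxy}-6-methylhept-5-en-2-yl]-5-hydroxy-7-methyl-3a,4,5,6,7,9a-hexahydrocycloocta[c]furan-1(3H)-one
Conditions: LiBH(s-Bu)3 (1.1 equiv), THF, −78 °C; AcOH
Reagents that add atoms: none
Why: Ketone reduction with a bulky borohydride, which should attack the carbonyl face anti to the branched C4 substituent and so give the 5S alcohol cis to that substituent, the lactone being inert at −78 °C.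

Step 12
Reactants: 19 (3aR,4R,5S,7S,8Z,9aR)-4-[(2S)-1-{[tert-butyl(diphenyl)silyl]oxy}-6-methylhept-5-en-2-yl]-5-hydroxy-7-methyl-3a,4,5,6,7,9a-hexahydrocycloocta[c]furan-1(3H)-one
Product: 20 (3aR,4R,5S,7S,8R,9R,9aR)-4-[(2S)-1-{[tert-butyl(diphenyl)silyl]oxy}-6-methylhept-5-en-2-yl]-5-hydroxy-7-methyl-8,9-methanodecahydrocycloocta[c]furan-1-one (cyclopropane CH2 cis to the C5 hydroxyl, trans to the C7 methyl)
Conditions: Et2Zn (2 equiv), CH2I2 (2 equiv), CH2Cl2, −20 to 0 °C
Reagents that add atoms: diiodomethane, ICI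
Why: Hydroxyl-directed Simmons–Smith cyclopropanation (Furukawa reagent): the zinc alkoxide at C5 should deliver the carbenoid across the ring to the Z C8=C9 bond on its own face, which is also the face anti to the C7 methyl group, faster than the undirected trisubstituted side-chain alkene reacts.

Step 13
Reactants: 20 (3aR,4R,5S,7S,8R,9R,9aR)-4-[(2S)-1-{[tert-butyl(diphenyl)silyl]oxy}-6-methylhept-5-en-2-yl]-5-hydroxy-7-methyl-8,9-methanodecahydrocycloocta[c]furan-1-one
Product: 22 (4R,5S,7S,8R,9R)-4-[(2S)-1-{[tert-butyl(diphenyl)silyl]oxy}-6-methylhept-5-en-2-yl]-5-hydroxy-7-methyl-8,9-methano-4,5,6,7,8,9-hexahydrocycloocta[c]furan-1(3H)-one, via 9a-phenylselanyl lactone 21 (not isolated)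
Conditions: LiN(i-Pr)2 (2.5 equiv), THF, −78 °C; PhSeBr; AcOH, then 30% H2O2, 0 °C to rt
Reagents that add atoms: none
Why: α-Selenenylation of the lactone enolate (alkoxide and enolate formed with excess base) places selenium anti to the C3a–C4 bond and hence syn to H-3a, so that oxidation to the selenoxide and syn elimination should give the tetrasubstituted butenolide C3a=C9a, elimination towards the cyclopropane being disfavoured by strain.

Step 14
Reactants: 22 (4R,5S,7S,8R,9R)-4-[(2S)-1-{[tert-butyl(diphenyl)silyl]oxy}-6-methylhept-5-en-2-yl]-5-hydroxy-7-methyl-8,9-methano-4,5,6,7,8,9-hexahydrocycloocta[c]furan-1(3H)-one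
Product: 23 (4R,5S,7S,8R,9R)-5-hydroxy-4-[(2S)-1-hydroxy-6-methylhept-5-en-2-yl]-7-methyl-8,9-methano-4,5,6,7,8,9-hexahydrocycloocta[c]furan-1(3H)-one
Conditions: Bu4NF, AcOH, THF, rt
Reagents that add atoms: none
Why: Fluoride cleavage of the silyl ether, buffered with acetic acid to keep the butenolide from base-induced isomerisation.

Step 15
Reactants: 23 (4R,5S,7S,8R,9R)-5-hydroxy-4-[(2S)-1-hydroxy-6-methylhept-5-en-2-yl]-7-methyl-8,9-methano-4,5,6,7,8,9-hexahydrocycloocta[c]furan-1(3H)-one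
Product: 24 (2S)-2-[(4R,5S,7S,8R,9R)-5-hydroxy-7-methyl-1-oxo-8,9-methano-1,3,4,5,6,7,8,9-octahydrocycloocta[c]furan-4-yl]-6-methylhept-5-en-1-yl acetate (CNP0267808.2)
Conditions: AcCl (1.05 equiv), 2,4,6-collidine, CH2Cl2, −78 °C
Reagents that add atoms: acetyl chloride, CC(Cl)=O
Why: Acylation at low temperature with a hindered pyridine base should acetylate the primary hydroxyl and leave the hindered secondary C5 hydroxyl free.

**Compound list**

1 | (tert-butyldimethylsilyloxy)acetaldehyde | O=CCO[Si](C)(C)C(C)(C)C | starting material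
2 | tert-butyl (triphenylphosphoranylidene)acetate | CC(C)(C)OC(=O)C=P(c1ccccc1)(c1ccccc1)c1ccccc1 | starting material
3 | tert-butyl (2E)-4-[(tert-butyldimethylsilyl)oxy]but-2-enoate | CC(C)(C)OC(=O)/C=C/CO[Si](C)(C)C(C)(C)C | intermediate
4 | 5-bromo-2-methylpent-2-ene | CC(C)=CCCBr | starting material
5 | furan-2(5H)-one | O=C1OCC=C1 | starting material
6 | (4-methylpent-3-en-1-yl)magnesium bromide (homoprenylmagnesium bromide) | CC(C)=CCC[Mg]Br | intermediate (not isolated)
7 | bis(4-methylpent-3-en-1-yl)zinc (bis(homoprenyl)zinc) | CC(C)=CCC[Zn]CCC=C(C)C | intermediate (not isolated)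
8 | (4S)-4-(4-methylpent-3-en-1-yl)dihydrofuran-2(3H)-one | O=C1OC[C@@H](CCC=C(C)C)C1 | intermediate
9 | tert-butyl (3S)-4-[(tert-butyldimethylsilyl)oxy]-3-[(3R,4S)-4-(4-methylpent-3-en-1-yl)-2-oxotetrahydrofuran-3-yl]butanoate | O=C1OC[C@@H](CCC=C(C)C)[C@@H]1[C@@H](CO[Si](C)(C)C(C)(C)C)CC(=O)OC(C)(C)C | intermediate
10 | tert-butyl (3S)-4-[(tert-butyldimethylsilyl)oxy]-3-[(3R,4S)-2-hydroxy-4-(4-methylpent-3-en-1-yl)tetrahydrofuran-3-yl]butanoate (anomeric mixture) | OC1OC[C@@H](CCC=C(C)C)[C@@H]1[C@@H](CO[Si](C)(C)C(C)(C)C)CC(=O)OC(C)(C)C | intermediate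
11 | tert-butyl (3S,4R,5S)-3-{[(tert-butyldimethylsilyl)oxy]methyl}-4-ethynyl-5-(hydroxymethyl)-9-methyldec-8-enoate | OC[C@@H](CCC=C(C)C)[C@@H](C#C)[C@@H](CO[Si](C)(C)C(C)(C)C)CC(=O)OC(C)(C)C | intermediate
12 | tert-butyl (3S,4R,5S)-3-{[(tert-butyldimethylsilyl)oxy]methyl}-5-({[tert-butyl(diphenyl)silyl]oxy}methyl)-4-ethynyl-9-methyldec-8-enoate | CC(C)(C)[Si](c1ccccc1)(c1ccccc1)OC[C@@H](CCC=C(C)C)[C@@H](C#C)[C@@H](CO[Si](C)(C)C(C)(C)C)CC(=O)OC(C)(C)C | intermediate
13 | tert-butyl (3S,4S,5S)-5-({[tert-butyl(diphenyl)silyl]oxy}methyl)-4-ethynyl-3-(hydroxymethyl)-9-methyldec-8-enoate (hydroxy ester) | CC(C)(C)[Si](c1ccccc1)(c1ccccc1)OC[C@@H](CCC=C(C)C)[C@@H](C#C)[C@@H](CO)CC(=O)OC(C)(C)C | intermediate (not isolated)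
14 | (4S)-4-[(3S,4S)-4-({[tert-butyl(diphenyl)silyl]oxy}methyl)-8-methylnon-7-en-1-yn-3-yl]dihydrofuran-2(3H)-one | CC(C)(C)[Si](c1ccccc1)(c1ccccc1)OC[C@@H](CCC=C(C)C)[C@@H](C#C)[C@@H]1CC(=O)OC1 | intermediate
15 | (2E)-but-2-enal | C/C=C/C=O | starting material
16 | (3S,4R)-4-[(3R,4S)-4-({[tert-butyl(diphenyl)silyl]oxy}methyl)-8-methylnon-7-en-1-yn-3-yl]-3-[(1S,2E)-1-hydroxybut-2-en-1-yl]dihydrofuran-2(3H)-one | CC(C)(C)[Si](c1ccccc1)(c1ccccc1)OC[C@@H](CCC=C(C)C)[C@@H](C#C)[C@@H]1[C@H](C(=O)OC1)[C@H](/C=C/C)O | intermediate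
17 | (3aS,4S,7R,7aR)-7-[(2S)-1-{[tert-butyl(diphenyl)silyl]oxy}-6-methylhept-5-en-2-yl]-6-methylidene-4-[(1E)-prop-1-en-1-yl]hexahydro-1H-furo[3,4-c]pyran-3-one | CC(C)(C)[Si](c1ccccc1)(c1ccccc1)OC[C@@H](CCC=C(C)C)[C@@H]1[C@@H]2[C@H](C(=O)OC2)[C@H](/C=C/C)OC1=C | intermediate
18 | (3aR,4R,7S,8Z,9aR)-4-[(2S)-1-{[tert-butyl(diphenyl)silyl]oxy}-6-methylhept-5-en-2-yl]-7-methyl-3a,4,6,7-tetrahydrocycloocta[c]furan-1,5(3H,9aH)-dione | CC(C)(C)[Si](c1ccccc1)(c1ccccc1)OC[C@@H](CCC=C(C)C)[C@@H]1[C@@H]2[C@H](C(=O)OC2)/C=C\[C@@H](C)CC1=O | intermediate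
19 | (3aR,4R,5S,7S,8Z,9aR)-4-[(2S)-1-{[tert-butyl(diphenyl)silyl]oxy}-6-methylhept-5-en-2-yl]-5-hydroxy-7-methyl-3a,4,5,6,7,9a-hexahydrocycloocta[c]furan-1(3H)-one | CC(C)(C)[Si](c1ccccc1)(c1ccccc1)OC[C@@H](CCC=C(C)C)[C@@H]1[C@@H]2[C@H](C(=O)OC2)/C=C\[C@@H](C)C[C@@H]1O | intermediate
20 | (3aR,4R,5S,7S,8R,9R,9aR)-4-[(2S)-1-{[tert-butyl(diphenyl)silyl]oxy}-6-methylhept-5-en-2-yl]-5-hydroxy-7-methyl-8,9-methanodecahydrocycloocta[c]furan-1-one | CC(C)(C)[Si](c1ccccc1)(c1ccccc1)OC[C@@H](CCC=C(C)C)[C@@H]1[C@@H]2[C@H](C(=O)OC2)[C@@H]2C[C@@H]2[C@@H](C)C[C@@H]1O | intermediate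
21 | 9a-(phenylselanyl) derivative of 20, selenium cis to H-3a (9a-phenylselanyl lactone) | CC(C)(C)[Si](c1ccccc1)(c1ccccc1)OC[C@@H](CCC=C(C)C)[C@@H]1[C@@H]2[C@](C(=O)OC2)([Se]c2ccccc2)[C@@H]2C[C@@H]2[C@@H](C)C[C@@H]1O | intermediate (not isolated)
22 | (4R,5S,7S,8R,9R)-4-[(2S)-1-{[tert-butyl(diphenyl)silyl]oxy}-6-methylhept-5-en-2-yl]-5-hydroxy-7-methyl-8,9-methano-4,5,6,7,8,9-hexahydrocycloocta[c]furan-1(3H)-one | CC(C)(C)[Si](c1ccccc1)(c1ccccc1)OC[C@@H](CCC=C(C)C)[C@@H]1C2=C(C(=O)OC2)[C@@H]2C[C@@H]2[C@@H](C)C[C@@H]1O | intermediate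
23 | (4R,5S,7S,8R,9R)-5-hydroxy-4-[(2S)-1-hydroxy-6-methylhept-5-en-2-yl]-7-methyl-8,9-methano-4,5,6,7,8,9-hexahydrocycloocta[c]furan-1(3H)-one | OC[C@@H](CCC=C(C)C)[C@@H]1C2=C(C(=O)OC2)[C@@H]2C[C@@H]2[C@@H](C)C[C@@H]1O | intermediate
24 | (2S)-2-[(4R,5S,7S,8R,9R)-5-hydroxy-7-methyl-1-oxo-8,9-methano-1,3,4,5,6,7,8,9-octahydrocycloocta[c]furan-4-yl]-6-methylhept-5-en-1-yl acetate | CC(=O)OC[C@@H](CCC=C(C)C)[C@@H]1C2=C(C(=O)OC2)[C@@H]2C[C@@H]2[C@@H](C)C[C@@H]1O | target

**Step count.** Total: 15 steps. Longest linear sequence: 14 steps (steps 2 to 15, from furan-2(5H)-one 5); step 1 supplies the Michael acceptor.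

**Steps most likely to fail**

Step 3 may suffer from poor simple diastereoselection at the new CH(CH2OTBS) centre, because the relay from the lactone to this centre rests on a transition-state model; the wrong relation would be carried into the aldol and the Claisen step. The fallback sets this centre by reagent control. It sets out from 8 and returns at 9. tert-Butyldimethyl(prop-2-yn-1-yloxy)silane is deprotonated with n-BuLi and acylated with di-tert-butyl dicarbonate to give tert-butyl 4-[(tert-butyldimethylsilyl)oxy]but-2-ynoate F1. The lithium enolate of 8 is added to F1 (THF, −78 °C) to give the β,β-disubstituted enoate tert-butyl (2E)-4-[(tert-butyldimethylsilyl)oxy]-3-[(3R,4S)-4-(4-methylpent-3-en-1-yl)-2-oxotetrahydrofuran-3-yl]but-2-enoate F2, in which the acidic lactone α-centre settles trans to its neighbour. A ligand-controlled copper hydride conjugate reduction (Cu(OAc)2, the enantiomer of 2,2'-bis(di-p-tolylphosphino)-1,1'-binaphthyl that gives 3S, polymethylhydrosiloxane, t-BuOH, PhMe) then delivers hydride to one face of the enoate and should give 9.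

Step 11 may deliver hydride to the wrong face of the ketone, since the conformation of the medium ring is not known; the wrong C5 configuration would also misdirect the cyclopropanation. The fallback corrects the centre by inversion. It sets out from 18 and returns at 19. The reduction would then give mainly the C5 epimer (3aR,4R,5R,7S,8Z,9aR)-4-[(2S)-1-{[tert-butyl(diphenyl)silyl]oxy}-6-methylhept-5-en-2-yl]-5-hydroxy-7-methyl-3a,4,5,6,7,9a-hexahydrocycloocta[c]furan-1(3H)-one F3. A Mitsunobu reaction (HCO2H, PPh3, diisopropyl azodicarboxylate, THF) should convert it with inversion into the 5S formate (3aR,4R,5S,7S,8Z,9aR)-4-[(2S)-1-{[tert-butyl(diphenyl)silyl]oxy}-6-methylhept-5-en-2-yl]-7-methyl-1-oxo-1,3,3a,4,5,6,7,9a-octahydrocycloocta[c]furan-5-yl formate F4, and mild methanolysis (KHCO3, MeOH, 0 °C) should give 19.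

Step 12 may fail through competing cyclopropanation of the electron-rich trisubstituted side-chain alkene, or through weak facial control if delivery from the C5 alkoxide across the ring is inefficient. The fallback changes the carbene source and the basis of selectivity. It sets out from 19 and returns at 20. Diazomethane with catalytic Pd(OAc)2 (Et2O, 0 °C) cyclopropanates strained cis-disubstituted ring alkenes but not trisubstituted alkenes, and should add to the C8=C9 bond from the face anti to the allylic C7 methyl group, which is the required face. This fallback makes no new compound F0.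

**Further compounds**

F1 | step 3 | tert-butyl 4-[(tert-butyldimethylsilyl)oxy]but-2-ynoate | CC(C)(C)OC(=O)C#CCO[Si](C)(C)C(C)(C)C
F2 | step 3 | tert-butyl (2E)-4-[(tert-butyldimethylsilyl)oxy]-3-[(3R,4S)-4-(4-methylpent-3-en-1-yl)-2-oxotetrahydrofuran-3-yl]but-2-enoate | O=C1OC[C@@H](CCC=C(C)C)[C@@H]1/C(CO[Si](C)(C)C(C)(C)C)=C\C(=O)OC(C)(C)C
F3 | step 11 | (3aR,4R,5R,7S,8Z,9aR)-4-[(2S)-1-{[tert-butyl(diphenyl)silyl]oxy}-6-methylhept-5-en-2-yl]-5-hydroxy-7-methyl-3a,4,5,6,7,9a-hexahydrocycloocta[c]furan-1(3H)-one | CC(C)(C)[Si](c1ccccc1)(c1ccccc1)OC[C@@H](CCC=C(C)C)[C@@H]1[C@@H]2[C@H](C(=O)OC2)/C=C\[C@@H](C)C[C@H]1O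
F4 | step 11 | (3aR,4R,5S,7S,8Z,9aR)-4-[(2S)-1-{[tert-butyl(diphenyl)silyl]oxy}-6-methylhept-5-en-2-yl]-7-methyl-1-oxo-1,3,3a,4,5,6,7,9a-octahydrocycloocta[c]furan-5-yl formate | CC(C)(C)[Si](c1ccccc1)(c1ccccc1)OC[C@@H](CCC=C(C)C)[C@@H]1[C@@H]2[C@H](C(=O)OC2)/C=C\[C@@H](C)C[C@@H]1OC=O
F0 | step 12 | none | none
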